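**Retrosynthetic overview**

1. The target is a linear hexamer A–O–B–O–C–O–D–O–E–O–F. The route rests on rings E and C, two identical benzene rings with oxygen on five adjacent carbons (E-1 to E-5, hydrogen only at E-6). In each, the oxygen at E-1 (C-1) is bonded to the doubly ortho-oxygenated carbon D-4 (B-4), and the oxygen at E-2 (C-2) must be the single free phenol.
2. Last disconnections: sixteen O-methyl groups (BBr3), then three aryl–oxygen bonds, from the ring A oxygen to B-1, from the C-2 oxygen to D-1 and from the E-2 oxygen to F-1. Each is made by Chan–Lam coupling of a hindered phenol with an arylboronic acid that has no ortho substituent.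
3. One diaryl ether phenol, 17 (ring D–O–ring E, equally ring B–O–ring C), is used twice. Its benzyloxy group is a latent boronic acid (OBn → OH → OTf → Bpin → B(OH)2).
4. 17 arises from cyclobutenone 14 by thermal ring expansion, which forms the bond between E-1 and E-2 and closes ring E, while the hindered ether from D-4 to E-1 is carried in on a Z enol ether. 14 comes from dimethyl squarate, a lithium aryloxyacetylide, MeOTf and semihydrogenation; the aryl part comes from syringaldehyde.
5. Ring order: rings A, B, D and F are bought as benzene rings; ring E (and, as the second copy of 17, ring C) is the only ring built, in step 6.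

Key step: step 6

Remark: rings are lettered from the 2,4,6-trihydroxyphenoxy end (A) to the 3,4,5-trihydroxyphenyl end (F). In each ring, carbon 1 bears the ether oxygen toward the ring A side; B-4, C-2, D-4 and E-2 bear the ether oxygen toward the ring F side. The target has no stereocentre. 2,4,6-Trimethoxyphenol and (3,4,5-trimethoxyphenyl)boronic acid are taken as catalogue compounds.

Remark: the two-carbon unit is introduced as an acetylide and reduced afterwards, because a 2-aryloxyvinyllithium can expel aryloxide and bromination of an aryl vinyl ether would attack the electron-rich ring.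

**Route**

Step 1
Reactants: 1 syringaldehyde (4-hydroxy-3,5-dimethoxybenzaldehyde)
Product: 3 2,6-dimethoxybenzene-1,4-diol, via aryl formate 2 (not isolated)
Conditions: H2O2 (30% aq.), NaOH, H2O–THF, N2, 0 °C to rt; then HCl, Na2S2O4 wash
Reagents that add atoms: hydrogen peroxide, OO
Why: Dakin oxidation of a para-hydroxybenzaldehyde, in which hydroperoxide adds to the aldehyde, the electron-rich aryl group migrates to oxygen and formate 2 is saponified in the flask; dithionite in the work-up should keep the air-sensitive hydroquinone reduced.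

Step 2
Reactants: 3 2,6-dimethoxybenzene-1,4-diol; 4 benzyl bromide
Product: 5 4-(benzyloxy)-2,6-dimethoxyphenol
Conditions: BnBr (1.0 equiv), K2CO3 (1.0 equiv), acetone (degassed), Ar, rt
Reagents that add atoms: none
Why: Williamson etherification with limiting base and halide, expected at the 4-hydroxyl because that hydroxyl lies between two hydrogens and is the more acidic one (two meta methoxy groups), whereas the 1-hydroxyl is shielded by two ortho methoxy groups.

Step 3
Reactants: 5 4-(benzyloxy)-2,6-dimethoxyphenol; 6 trichloroethylene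
Product: 8 5-(benzyloxy)-2-{[(E)-1,2-dichloroethenyl]oxy}-1,3-dimethoxybenzene, via dichloroacetylene 7 (not isolated)
Conditions: K2CO3, DMF, 70 °C
Reagents that add atoms: none
Why: Base-mediated dichlorovinylation of a phenol, in which K2CO3 dehydrochlorinates trichloroethylene to dichloroacetylene, the phenoxide adds anti and protonation gives the E ether; the slim sp-hybridised electrophile should tolerate the two ortho methoxy groups.

Step 4
Reactants: 8 5-(benzyloxy)-2-{[(E)-1,2-dichloroethenyl]oxy}-1,3-dimethoxybenzene; 9 dimethyl squarate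
Product: 13 rac-4-{[4-(benzyloxy)-2,6-dimethoxyphenoxy]ethynyl}-2,3,4-trimethoxycyclobut-2-en-1-one, via chloroalkynyl ether 10 (not isolated), via lithium acetylide 11 (not isolated), via lithium alkoxide 12 (not isolated)
Conditions: n-BuLi (2.0 equiv), THF, −78 to −40 °C; then 9, THF, −78 °C; then MeOTf, −78 to 0 °C
Reagents that add atoms: methyl trifluoromethanesulfonate, COS(=O)(=O)C(F)(F)F
Why: Deprotonation with chloride loss and then chlorine–lithium exchange should turn the dichlorovinyl ether into the lithium aryloxyacetylide, which adds 1,2 to one squarate carbonyl (alkynyllithium addition to a squarate ester), and the tertiary lithium alkoxide is O-methylated in the flask; the new stereocentre is racemic and is erased in step 6.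

Step 5
Reactants: 13 rac-4-{[4-(benzyloxy)-2,6-dimethoxyphenoxy]ethynyl}-2,3,4-trimethoxycyclobut-2-en-1-one
Product: 14 rac-4-[(Z)-2-[4-(benzyloxy)-2,6-dimethoxyphenoxy]ethenyl]-2,3,4-trimethoxycyclobut-2-en-1-one
Conditions: H2 (1 atm), Pd/CaCO3 poisoned with Pb(OAc)2 (Lindlar catalyst), quinoline, EtOAc, rt
Reagents that add atoms: none
Why: Lindlar semihydrogenation adds hydrogen syn to the ynol ether and should stop at the Z enol ether, while the benzyl ether, the tetrasubstituted dimethoxy alkene and the ketone are not reduced on the poisoned catalyst.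

Step 6
Reactants: 14 rac-4-[(Z)-2-[4-(benzyloxy)-2,6-dimethoxyphenoxy]ethenyl]-2,3,4-trimethoxycyclobut-2-en-1-one
Product: 17 6-[4-(benzyloxy)-2,6-dimethoxyphenoxy]-2,3,4-trimethoxyphenol, via dienylketene 15 (not isolated), via cyclohexadienone 16 (not isolated)
Conditions: toluene (degassed, 0.01 M), 110 °C, Ar
Reagents that add atoms: none
Why: Heating should open the cyclobutenone by conrotatory 4π-electrocyclic cleavage of the bond between the carbonyl carbon and the quaternary ring carbon, the methoxy group on the quaternary carbon turning outward and the aryloxyvinyl group inward, so that dienylketene 15 has the vinyl group cis to the ketene. A thermal disrotatory 6π-electrocyclisation then joins the ketene carbon to the aryloxy-bearing vinyl carbon (the bond between E-1 and E-2) and closes the six-membered ring E as cyclohexa-2,4-dienone 16, which enolises to the phenol. The closest known reaction type is the thermal ring expansion of squarate-derived 4-alkenyl-4-alkoxycyclobutenones to hydroquinone monoethers. No stereocentre is formed, and the one in 14 is destroyed. The selectivity needed is the torquoselectivity of the ring opening, secured by the strong outward preference of the donor methoxy group on the quaternary carbon; the substituent pattern is fixed by connectivity, the ketene oxygen becoming the free hydroxyl at E-2, the methoxy group of the quaternary carbon becoming the methoxy group at E-5 and the aryloxy group ending at E-1 next to the hydrogen at E-6. The ketene terminus carries no substituent, so the inward Z aryloxy group should not block the closure.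

Step 7
Reactants: 17 6-[4-(benzyloxy)-2,6-dimethoxyphenoxy]-2,3,4-trimethoxyphenol; 18 (3,4,5-trimethoxyphenyl)boronic acid
Product: 19 5-(benzyloxy)-1,3-dimethoxy-2-[3,4,5-trimethoxy-2-(3,4,5-trimethoxyphenoxy)phenoxy]benzene (rings D–E–F, benzyl ether on carbon 1 of ring D)
Conditions: Cu(OAc)2 (2 equiv), pyridine, 4 Å MS, CH2Cl2, rt, open to dry air
Reagents that add atoms: none
Why: Chan–Lam coupling, in which the boronic acid transmetalates to divalent copper and the aryl copper phenoxide collapses by reductive elimination; the aryl partner has no ortho substituent, which is what should let the doubly ortho-substituted phenol at E-2 couple.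

Step 8
Reactants: 19 (rings D–E–F, benzyl ether on carbon 1 of ring D)
Product: 20 3,5-dimethoxy-4-[3,4,5-trimethoxy-2-(3,4,5-trimethoxyphenoxy)phenoxy]phenol
Conditions: H2 (1 atm), Pd/C, EtOAc–MeOH, rt
Reagents that add atoms: none
Why: Catalytic hydrogenolysis of the benzyl ether; aryl methyl ethers and diaryl ethers are inert under these conditions.

Step 9
Reactants: 20 3,5-dimethoxy-4-[3,4,5-trimethoxy-2-(3,4,5-trimethoxyphenoxy)phenoxy]phenol
Product: 21 3,5-dimethoxy-4-[3,4,5-trimethoxy-2-(3,4,5-trimethoxyphenoxy)phenoxy]phenyl trifluoromethanesulfonate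
Conditions: Tf2O, pyridine, CH2Cl2, 0 °C
Reagents that add atoms: trifluoromethanesulfonic anhydride, O=S(=O)(OS(=O)(=O)C(F)(F)F)C(F)(F)F
Why: O-sulfonylation of an unhindered phenol (two ortho hydrogens) gives the aryl triflate.

Step 10
Reactants: 21 (trimer D–E–F, triflate on carbon 1 of ring D)
Product: 22 2-{3,5-dimethoxy-4-[3,4,5-trimethoxy-2-(3,4,5-trimethoxyphenoxy)phenoxy]phenyl}-4,4,5,5-tetramethyl-1,3,2-dioxaborolane
Conditions: B2pin2, PdCl2(dppf), dppf, KOAc, dioxane, 85 °C
Reagents that add atoms: bis(pinacolato)diboron, CC1(C)OB(OC1(C)C)B1OC(C)(C)C(C)(C)O1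
Why: Miyaura borylation by oxidative addition of the aryl triflate to zerovalent palladium, acetate-assisted transmetalation with the diboron and reductive elimination.

Step 11
Reactants: 22 (trimer D–E–F, pinacol boronate on carbon 1 of ring D)
Product: 23 {3,5-dimethoxy-4-[3,4,5-trimethoxy-2-(3,4,5-trimethoxyphenoxy)phenoxy]phenyl}boronic acid
Conditions: NaIO4, NH4OAc, acetone–H2O, rt
Reagents that add atoms: water, O
Why: Oxidative removal of pinacol, in which periodate cleaves the diol released by hydrolysis and so drives the ester to the free boronic acid; the substrate has no phenol or other group that periodate oxidises.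

Step 12
Reactants: 23 (trimer D–E–F, boronic acid on carbon 1 of ring D); 17 6-[4-(benzyloxy)-2,6-dimethoxyphenoxy]-2,3,4-trimethoxyphenol
Product: 24 pentamer B–C–D–E–F as its thirteen-fold methyl ether with a benzyl ether on carbon 1 of ring B (ring B 3,5-dimethoxy; oxygen bridge from B-4 to C-1; ring C 3,4,5-trimethoxy; oxygen bridge from C-2 to D-1; ring D 3,5-dimethoxy; oxygen bridge from D-4 to E-1; ring E 3,4,5-trimethoxy; oxygen bridge from E-2 to F-1; ring F 3,4,5-trimethoxy)
Conditions: Cu(OAc)2 (2 equiv), pyridine, 4 Å MS, CH2Cl2, rt, open to dry air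
Reagents that add atoms: none
Why: Chan–Lam coupling as in step 7; the second copy of 17 supplies rings B and C through its hindered phenol at C-2, and the boronic acid on ring D has two ortho hydrogens.

Step 13
Reactants: 24 (pentamer, benzyl ether on carbon 1 of ring B)
Product: 25 pentamer B–C–D–E–F with a free phenol on carbon 1 of ring B
Conditions: H2 (1 atm), Pd/C, EtOAc–MeOH, rt
Reagents that add atoms: none
Why: Catalytic hydrogenolysis of the benzyl ether, as in step 8.

Step 14
Reactants: 25 (pentamer, phenol on carbon 1 of ring B)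
Product: 26 pentamer B–C–D–E–F with a trifluoromethanesulfonate on carbon 1 of ring B
Conditions: Tf2O, pyridine, CH2Cl2, 0 °C
Reagents that add atoms: trifluoromethanesulfonic anhydride, O=S(=O)(OS(=O)(=O)C(F)(F)F)C(F)(F)F
Why: O-sulfonylation of the unhindered ring B phenol, as in step 9.

Step 15
Reactants: 26 (pentamer, triflate on carbon 1 of ring B)
Product: 27 pentamer B–C–D–E–F with a pinacol boronate on carbon 1 of ring B
Conditions: B2pin2, PdCl2(dppf), dppf, KOAc, dioxane, 85 °C
Reagents that add atoms: bis(pinacolato)diboron, CC1(C)OB(OC1(C)C)B1OC(C)(C)C(C)(C)O1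
Why: Miyaura borylation of the aryl triflate, as in step 10.

Step 16
Reactants: 27 (pentamer, pinacol boronate on carbon 1 of ring B)
Product: 28 pentamer B–C–D–E–F with a boronic acid on carbon 1 of ring B
Conditions: NaIO4, NH4OAc, acetone–H2O, rt
Reagents that add atoms: water, O
Why: Periodate-driven hydrolysis of the pinacol ester, as in step 11.

Step 17
Reactants: 28 (pentamer, boronic acid on carbon 1 of ring B); 29 2,4,6-trimethoxyphenol
Product: 30 hexadecamethyl ether of the target (hexamer A–F, every hydroxyl as OMe)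
Conditions: Cu(OAc)2 (2 equiv), pyridine, 4 Å MS, CH2Cl2, rt, open to dry air
Reagents that add atoms: none
Why: Chan–Lam coupling of the doubly ortho-methoxylated ring A phenol with the unhindered ring B boronic acid, the same pairing of partners as in steps 7 and 12.

Step 18
Reactants: 30 hexadecamethyl ether of the target
Product: 31 CNP0114537.0 (target)
Conditions: BBr3 (excess), CH2Cl2, −78 °C to rt, Ar; then MeOH, degassed H2O
Reagents that add atoms: none
Why: Lewis acid demethylation, in which boron binds each methoxy oxygen and bromide attacks the methyl carbon by SN2; the diaryl ether bonds have no sp3 carbon to attack and should survive.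

**Compound list**

1 | syringaldehyde (4-hydroxy-3,5-dimethoxybenzaldehyde) | COc1cc(C=O)cc(OC)c1O | starting material
2 | 4-hydroxy-3,5-dimethoxyphenyl formate (not isolated) | COc1cc(OC=O)cc(OC)c1O | intermediate
3 | 2,6-dimethoxybenzene-1,4-diol | COc1cc(O)cc(OC)c1O | intermediate
4 | benzyl bromide | BrCc1ccccc1 | starting material
5 | 4-(benzyloxy)-2,6-dimethoxyphenol | COc1cc(OCc2ccccc2)cc(OC)c1O | intermediate
6 | trichloroethylene | ClC=C(Cl)Cl | starting material
7 | dichloroacetylene (not isolated) | ClC#CCl | intermediate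
8 | 5-(benzyloxy)-2-{[(E)-1,2-dichloroethenyl]oxy}-1,3-dimethoxybenzene | Cl/C=C(/Cl)Oc1c(OC)cc(OCc2ccccc2)cc1OC | intermediate
9 | dimethyl squarate (3,4-dimethoxycyclobut-3-ene-1,2-dione) | COC1=C(OC)C(=O)C1=O | starting material
10 | 5-(benzyloxy)-2-[(chloroethynyl)oxy]-1,3-dimethoxybenzene (not isolated) | ClC#COc1c(OC)cc(OCc2ccccc2)cc1OC | intermediate
11 | lithium [4-(benzyloxy)-2,6-dimethoxyphenoxy]acetylide (not isolated) | [Li]C#COc1c(OC)cc(OCc2ccccc2)cc1OC | intermediate
12 | lithium 1-{[4-(benzyloxy)-2,6-dimethoxyphenoxy]ethynyl}-2,3-dimethoxy-4-oxocyclobut-2-en-1-olate (racemic, not isolated) | [Li]OC1(C#COc2c(OC)cc(OCc3ccccc3)cc2OC)C(OC)=C(OC)C1=O | intermediate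
13 | rac-4-{[4-(benzyloxy)-2,6-dimethoxyphenoxy]ethynyl}-2,3,4-trimethoxycyclobut-2-en-1-one | COC1=C(OC)C(OC)(C#COc2c(OC)cc(OCc3ccccc3)cc2OC)C1=O | intermediate
14 | rac-4-[(Z)-2-[4-(benzyloxy)-2,6-dimethoxyphenoxy]ethenyl]-2,3,4-trimethoxycyclobut-2-en-1-one (key-step precursor) | COC1=C(OC)C(OC)(/C=C\Oc2c(OC)cc(OCc3ccccc3)cc2OC)C1=O | intermediate
15 | (3Z,5Z)-6-[4-(benzyloxy)-2,6-dimethoxyphenoxy]-2,3,4-trimethoxyhexa-1,3,5-trien-1-one (dienylketene, not isolated) | O=C=C(OC)/C(OC)=C(OC)\C=C/Oc1c(OC)cc(OCc2ccccc2)cc1OC | intermediate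
16 | rac-6-[4-(benzyloxy)-2,6-dimethoxyphenoxy]-2,3,4-trimethoxycyclohexa-2,4-dien-1-one (not isolated) | COC1=CC(Oc2c(OC)cc(OCc3ccccc3)cc2OC)C(=O)C(OC)=C1OC | intermediate
17 | 6-[4-(benzyloxy)-2,6-dimethoxyphenoxy]-2,3,4-trimethoxyphenol (key-step product) | COc1cc(OCc2ccccc2)cc(OC)c1Oc1cc(OC)c(OC)c(OC)c1O | intermediate
18 | (3,4,5-trimethoxyphenyl)boronic acid | COc1cc(B(O)O)cc(OC)c1OC | starting material
19 | 5-(benzyloxy)-1,3-dimethoxy-2-[3,4,5-trimethoxy-2-(3,4,5-trimethoxyphenoxy)phenoxy]benzene | COc1cc(OCc2ccccc2)cc(OC)c1Oc1cc(OC)c(OC)c(OC)c1Oc1cc(OC)c(OC)c(OC)c1 | intermediate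
20 | 3,5-dimethoxy-4-[3,4,5-trimethoxy-2-(3,4,5-trimethoxyphenoxy)phenoxy]phenol | COc1cc(O)cc(OC)c1Oc1cc(OC)c(OC)c(OC)c1Oc1cc(OC)c(OC)c(OC)c1 | intermediate
21 | 3,5-dimethoxy-4-[3,4,5-trimethoxy-2-(3,4,5-trimethoxyphenoxy)phenoxy]phenyl trifluoromethanesulfonate | COc1cc(OS(=O)(=O)C(F)(F)F)cc(OC)c1Oc1cc(OC)c(OC)c(OC)c1Oc1cc(OC)c(OC)c(OC)c1 | intermediate
22 | 2-{3,5-dimethoxy-4-[3,4,5-trimethoxy-2-(3,4,5-trimethoxyphenoxy)phenoxy]phenyl}-4,4,5,5-tetramethyl-1,3,2-dioxaborolane | COc1cc(B2OC(C)(C)C(C)(C)O2)cc(OC)c1Oc1cc(OC)c(OC)c(OC)c1Oc1cc(OC)c(OC)c(OC)c1 | intermediate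
23 | {3,5-dimethoxy-4-[3,4,5-trimethoxy-2-(3,4,5-trimethoxyphenoxy)phenoxy]phenyl}boronic acid | COc1cc(B(O)O)cc(OC)c1Oc1cc(OC)c(OC)c(OC)c1Oc1cc(OC)c(OC)c(OC)c1 | intermediate
24 | pentamer B–C–D–E–F, methyl ethers, benzyl ether on carbon 1 of ring B | COc1cc(OCc2ccccc2)cc(OC)c1Oc1cc(OC)c(OC)c(OC)c1Oc1cc(OC)c(Oc2cc(OC)c(OC)c(OC)c2Oc2cc(OC)c(OC)c(OC)c2)c(OC)c1 | intermediate
25 | pentamer B–C–D–E–F, methyl ethers, free phenol on carbon 1 of ring B | COc1cc(O)cc(OC)c1Oc1cc(OC)c(OC)c(OC)c1Oc1cc(OC)c(Oc2cc(OC)c(OC)c(OC)c2Oc2cc(OC)c(OC)c(OC)c2)c(OC)c1 | intermediate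
26 | pentamer B–C–D–E–F, methyl ethers, trifluoromethanesulfonate on carbon 1 of ring B | COc1cc(OS(=O)(=O)C(F)(F)F)cc(OC)c1Oc1cc(OC)c(OC)c(OC)c1Oc1cc(OC)c(Oc2cc(OC)c(OC)c(OC)c2Oc2cc(OC)c(OC)c(OC)c2)c(OC)c1 | intermediate
27 | pentamer B–C–D–E–F, methyl ethers, pinacol boronate on carbon 1 of ring B | COc1cc(B2OC(C)(C)C(C)(C)O2)cc(OC)c1Oc1cc(OC)c(OC)c(OC)c1Oc1cc(OC)c(Oc2cc(OC)c(OC)c(OC)c2Oc2cc(OC)c(OC)c(OC)c2)c(OC)c1 | intermediate
28 | pentamer B–C–D–E–F, methyl ethers, boronic acid on carbon 1 of ring B | COc1cc(B(O)O)cc(OC)c1Oc1cc(OC)c(OC)c(OC)c1Oc1cc(OC)c(Oc2cc(OC)c(OC)c(OC)c2Oc2cc(OC)c(OC)c(OC)c2)c(OC)c1 | intermediate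
29 | 2,4,6-trimethoxyphenol | COc1cc(OC)c(O)c(OC)c1 | starting material
30 | hexadecamethyl ether of the target | COc1cc(OC)c(Oc2cc(OC)c(Oc3cc(OC)c(OC)c(OC)c3Oc3cc(OC)c(Oc4cc(OC)c(OC)c(OC)c4Oc4cc(OC)c(OC)c(OC)c4)c(OC)c3)c(OC)c2)c(OC)c1 | intermediate
31 | CNP0114537.0 | Oc1cc(O)c(Oc2cc(O)c(Oc3cc(O)c(O)c(O)c3Oc3cc(O)c(Oc4cc(O)c(O)c(O)c4Oc4cc(O)c(O)c(O)c4)c(O)c3)c(O)c2)c(O)c1 | target

**Step count and risks**

Total step count: 18. Longest linear sequence: 18 steps (1 to 31; compound 17 enters twice, in steps 7 and 12).

Steps most likely to fail: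

Step 6. The ketene released on ring opening may be diverted before it closes (dimerisation, capture by traces of water), or the acid- and heat-sensitive enol ether may decompose before the four-membered ring opens. The fallback forms the hindered ether between D-4 and E-1 by arylation instead. It sets out from phenol 5. Rieche formylation of 5-bromo-1,2,3-trimethoxybenzene (Cl2CHOMe, TiCl4, CH2Cl2) gives 6-bromo-2,3,4-trimethoxybenzaldehyde F1. Ullmann coupling of 5 with it (CuI, picolinic acid, K3PO4, DMSO, 90 °C), helped by the ortho aldehyde, should give 6-[4-(benzyloxy)-2,6-dimethoxyphenoxy]-2,3,4-trimethoxybenzaldehyde F2. Dakin oxidation with mCPBA in CH2Cl2 gives 6-[4-(benzyloxy)-2,6-dimethoxyphenoxy]-2,3,4-trimethoxyphenyl formate F3, and K2CO3 in MeOH frees the phenol, so the path comes back at 17.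

Step 12 (the same concern applies to steps 7 and 17). Ligation of the hindered phenol to copper may be slow, so that protodeboronation and oxidative hydroxylation of the boronic acid, or oxidation of the electron-rich phenol by divalent copper and air, take over. The fallback is a redox-neutral palladium coupling without oxidant. It sets out from triflate 21 and phenol 17, which are joined by palladium-catalysed diaryl ether synthesis through a zerovalent/divalent palladium cycle (Pd(OAc)2, tBuXPhos, K3PO4, toluene, 100 °C, Ar). It comes back at 24 and makes no new compound (F0).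

Step 18. Cleavage of sixteen methyl ethers may stop short, and the free polyphenol may be lost by air oxidation and irreversible adsorption during isolation. The fallback isolates the product in masked form. It sets out from 30: after the BBr3 treatment the crude material is acetylated without purification (Ac2O, pyridine, DMAP) to the hexadecaacetate of the target F4, which can be chromatographed on silica and separated from under-cleaved material. Deacetylation under argon (HCl generated from AcCl in degassed MeOH, or catalytic NaOMe as in a Zemplén deacetylation) then returns to 31.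

**Further compounds**

F1 | step 6 | 6-bromo-2,3,4-trimethoxybenzaldehyde | COc1cc(Br)c(C=O)c(OC)c1OC
F2 | step 6 | 6-[4-(benzyloxy)-2,6-dimethoxyphenoxy]-2,3,4-trimethoxybenzaldehyde | COc1cc(OCc2ccccc2)cc(OC)c1Oc1cc(OC)c(OC)c(OC)c1C=O
F3 | step 6 | 6-[4-(benzyloxy)-2,6-dimethoxyphenoxy]-2,3,4-trimethoxyphenyl formate | COc1cc(OCc2ccccc2)cc(OC)c1Oc1cc(OC)c(OC)c(OC)c1OC=O
F0 | step 12 | none | none
F4 | step 18 | hexadecaacetate of the target | CC(=O)Oc1cc(OC(C)=O)c(Oc2cc(OC(C)=O)c(Oc3cc(OC(C)=O)c(OC(C)=O)c(OC(C)=O)c3Oc3cc(OC(C)=O)c(Oc4cc(OC(C)=O)c(OC(C)=O)c(OC(C)=O)c4Oc4cc(OC(C)=O)c(OC(C)=O)c(OC(C)=O)c4)c(OC(C)=O)c3)c(OC(C)=O)c2)c(OC(C)=O)c1
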